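**Plan**

- Cuts: (a) the bond from the C6 methylene to pyrone C3 (o-quinone methide plus 4-hydroxy-2-pyrone); (b) the C8–acyl bond (aryllithium plus Weinreb amide); (c) both bonds that tie the pyran ring to the benzene ring, O1–C8a and C4–C4a, which go back to an aryne (C4a≡C8a) and the C=O of 3-methylbut-2-enal.
- Enabling feature: the pyran ring O1–C2(Me)2–C3=C4–C4a=C8a is a 2H-chromene, the closed valence isomer of the o-quinone methide O1=C8a–C4a=C4–C3=C2. That oxatriene is in turn the ring-opened form of a benzoxete (O1, C4, C4a, C8a) carrying the C3=C2 vinyl group on C4. The oxygen on C5, next to C4a, polarises the aryne so that O1 ends on C8a.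
- Forward order: the bought benzene ring is dressed first (two MOM ethers, a methoxymethyl carbon at the future C6, a silyl/triflate pair at C4a/C8a). The aryne annulation then gives benzoxete, then pyran ring, and leaves C8–H as the only ring C–H. Acylation there, MOM removal and the methylene bridge to the separately made pyrone ring finish the route.
- Stereochemistry: the single stereocentre is bought as (S)-2-methylbutanoic acid and enters as its Weinreb amide; the ketone appears only on work-up and only acidic steps follow.

Key step: step 6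

Remark on the chemistry: silyl enol ether 22 is used as its E/Z mixture, since both isomers should give the same pyrone; benzoxete 12 is a transient racemate.

**Route**

Step 1
Reactants: 1 phloroglucinol
Product: 2 3,5-bis(methoxymethoxy)phenol
Conditions: MOMCl (2.0 equiv), i-Pr2NEt (2.2 equiv), CH2Cl2/DMF, 0 °C to rt; bis-ether separated from mono- and tris-ether by chromatography
Reagents that add atoms: chloromethyl methyl ether, COCCl
Why: Williamson-type O-alkylation of the C3-symmetric triol by a hard α-chloro ether, so that only one bis-ether is possible and the statistical by-products can be recycled.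

Step 2
Reactants: 2 3,5-bis(methoxymethoxy)phenol
Product: 3 triethyl[3,5-bis(methoxymethoxy)phenoxy]silane
Conditions: TESCl, imidazole, CH2Cl2, 0 °C to rt
Reagents that add atoms: chlorotriethylsilane, CC[Si](Cl)(CC)CC
Why: Standard O-silylation; the silyl ether is a poor metalation director and is the silicon source for the later O-to-C shift.

Step 3
Reactants: 3 triethyl[3,5-bis(methoxymethoxy)phenoxy]silane
Product: 5 triethyl[4-(methoxymethyl)-3,5-bis(methoxymethoxy)phenoxy]silane, via aryllithium 4 (not isolated)
Conditions: s-BuLi, TMEDA, THF, −78 °C; then MOMCl, −78 °C to 0 °C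
Reagents that add atoms: chloromethyl methyl ether, COCCl
Why: Directed ortho-metalation at the one position flanked by two chelating OMOM groups (the bulky, weakly basic silyloxy group does not compete), then C-alkylation of the aryllithium by the α-chloro ether.

Step 4
Reactants: 5 triethyl[4-(methoxymethyl)-3,5-bis(methoxymethoxy)phenoxy]silane
Product: 6 [2-bromo-4-(methoxymethyl)-3,5-bis(methoxymethoxy)phenoxy]triethylsilane
Conditions: NBS (1.0 equiv), MeCN, −20 °C to 0 °C, dark
Reagents that add atoms: N-bromosuccinimide, O=C1CCC(=O)N1Br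
Why: Electrophilic aromatic bromination of a very electron-rich ring whose two remaining C–H positions are equivalent by symmetry, so a single monobromide is expected with one equivalent of reagent.

Step 5
Reactants: 6 [2-bromo-4-(methoxymethyl)-3,5-bis(methoxymethoxy)phenoxy]triethylsilane
Product: 9 4-(methoxymethyl)-3,5-bis(methoxymethoxy)-2-(triethylsilyl)phenyl trifluoromethanesulfonate, via aryllithium 7 (not isolated), via lithium phenoxide 8 (not isolated)
Conditions: n-BuLi (1.05 equiv), THF, −78 °C to −30 °C; then Tf2O, −78 °C
Reagents that add atoms: trifluoromethanesulfonic anhydride, O=S(=O)(OS(=O)(=O)C(F)(F)F)C(F)(F)F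
Why: Bromine–lithium exchange, anionic 1,3 O-to-C silyl shift (retro-Brook) and triflation of the resulting phenoxide, the standard one-pot entry to ortho-silylaryl triflates.

Step 6
Reactants: 9 4-(methoxymethyl)-3,5-bis(methoxymethoxy)-2-(triethylsilyl)phenyl trifluoromethanesulfonate; 10 3-methylbut-2-enal
Product: 14 6-(methoxymethyl)-5,7-bis(methoxymethoxy)-2,2-dimethyl-2H-chromene, via aryne 11 (not isolated), via benzoxete 12 (not isolated), via o-quinone methide 13 (not isolated)
Conditions: CsF (3 equiv), 10 (5 equiv), MeCN, rt to 50 °C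
Reagents that add atoms: none
Why: Fluoride removes the silyl group with loss of triflate to give aryne 11; the carbonyl oxygen of 10 adds to the aryne carbon remote from the flanking OMOM group, and the aryl anion, now next to that oxygen, closes on the oxocarbenium carbon to give benzoxete 12 (formal [2+2], C–C bond formed last in an ionic four-membered closure). The closest known reaction type is the annulation of arynes with α,β-unsaturated aldehydes to 2H-chromenes, an extension of aryne–carbonyl [2+2] chemistry. The strained four-membered ring opens by thermal 4π electrocyclic ring opening to o-quinone methide 13, whose 1-oxatriene closes by thermal disrotatory oxa-6π electrocyclisation, so the four-membered ring grows by the two alkene carbons of the enal into the pyran ring. No stereocentre survives: C2 of 12 is transient and the product ring has none. The step needs regioselectivity (oxygen on the future C8a, not C4a) and periselectivity ([2+2] at C=O and not an ene reaction, a [4+2] addition or capture of 13 by a second aryne). The first should be secured by the polarisation of the aryne by the alkoxy group on the adjacent carbon, the second by excess enal and by the fast intramolecular 6π closure of the Z-configured 13.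

Step 7
Reactants: 15 (S)-2-methylbutanoic acid
Product: 17 (S)-N-methoxy-N,2-dimethylbutanamide, via acyl imidazole 16 (not isolated)
Conditions: CDI, CH2Cl2, 0 °C to rt; then MeNHOMe·HCl, rt
Reagents that add atoms: N,O-dimethylhydroxylamine hydrochloride, CNOC.Cl
Why: Amide formation through the acyl imidazole without added strong base, so the α-stereocentre of the chiral-pool acid should be retained.

Step 8
Reactants: 14 6-(methoxymethyl)-5,7-bis(methoxymethoxy)-2,2-dimethyl-2H-chromene; 17 (S)-N-methoxy-N,2-dimethylbutanamide
Product: 19 (2S)-1-[6-(methoxymethyl)-5,7-bis(methoxymethoxy)-2,2-dimethyl-2H-chromen-8-yl]-2-methylbutan-1-one, via aryllithium 18 (not isolated)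
Conditions: s-BuLi, TMEDA, THF, −78 °C; then 17, −78 °C to −20 °C; aqueous work-up
Reagents that add atoms: none
Why: Directed ortho-metalation at the only ring C–H (C8, flanked by the 7-OMOM group and the ring oxygen), then Weinreb ketone synthesis, in which the chelated tetrahedral adduct persists until work-up so the (S) centre brought in with 17 is never exposed to base as a ketone.

Step 9
Reactants: 19 (2S)-1-[6-(methoxymethyl)-5,7-bis(methoxymethoxy)-2,2-dimethyl-2H-chromen-8-yl]-2-methylbutan-1-one
Product: 20 (2S)-1-[5,7-dihydroxy-6-(methoxymethyl)-2,2-dimethyl-2H-chromen-8-yl]-2-methylbutan-1-one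
Conditions: HCl (3 M aq., cat.), MeOH, 40 °C
Reagents that add atoms: none
Why: Acid-catalysed transacetalisation of the two MOM ethers to methanol; the labile benzylic methyl ether can only re-form in methanol, every ring position is substituted so released formaldehyde equivalents cannot alkylate the arene, and mild acid should not enolise the ketone.

Step 10
Reactants: 21 pentan-3-one
Product: 22 (pent-2-en-3-yloxy)trimethylsilane
Conditions: TMSOTf, Et3N, CH2Cl2, 0 °C to rt
Reagents that add atoms: trimethylsilyl trifluoromethanesulfonate, C[Si](C)(C)OS(=O)(=O)C(F)(F)F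
Why: Soft enolisation and O-silylation of a symmetric ketone, so only one constitutional enol ether can form.

Step 11
Reactants: 22 (pent-2-en-3-yloxy)trimethylsilane; 23 malonyl dichloride
Product: 24 6-ethyl-4-hydroxy-5-methyl-2H-pyran-2-one
Conditions: Et2O, −78 °C to rt
Reagents that add atoms: none
Why: Pyrone synthesis from a silyl enol ether and malonyl dichloride (C-acylation at the enol carbon, then lactonisation through the enol oxygen), which places methyl on C5 and ethyl on C6.

Step 12
Reactants: 20 (2S)-1-[5,7-dihydroxy-6-(methoxymethyl)-2,2-dimethyl-2H-chromen-8-yl]-2-methylbutan-1-one; 24 6-ethyl-4-hydroxy-5-methyl-2H-pyran-2-one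
Product: 26 3-({5,7-dihydroxy-2,2-dimethyl-8-[(2S)-2-methylbutanoyl]-2H-chromen-6-yl}methyl)-6-ethyl-4-hydroxy-5-methyl-2H-pyran-2-one, via o-quinone methide 25 (not isolated)
Conditions: 24 (1.5 equiv), AcOH (cat.), 1,4-dioxane, 70 °C
Reagents that add atoms: none
Why: Loss of methanol from the doubly ortho-hydroxylated benzylic ether gives o-quinone methide 25, which is captured at its exocyclic CH2 by C3 of the enolic 4-hydroxy-2-pyrone (conjugate addition of a vinylogous acid, as in the assembly of methylene-bridged acylphloroglucinols), and tautomerisation restores the arene without touching the stereocentre.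

**Compound list**

1 | phloroglucinol (benzene-1,3,5-triol) | Oc1cc(O)cc(O)c1 | starting material
2 | 3,5-bis(methoxymethoxy)phenol | COCOc1cc(O)cc(OCOC)c1 | intermediate
3 | triethyl[3,5-bis(methoxymethoxy)phenoxy]silane | COCOc1cc(OCOC)cc(O[Si](CC)(CC)CC)c1 | intermediate
4 | [2,6-bis(methoxymethoxy)-4-(triethylsilyloxy)phenyl]lithium | [Li]c1c(OCOC)cc(O[Si](CC)(CC)CC)cc1OCOC | intermediate
5 | triethyl[4-(methoxymethyl)-3,5-bis(methoxymethoxy)phenoxy]silane | COCc1c(OCOC)cc(O[Si](CC)(CC)CC)cc1OCOC | intermediate
6 | [2-bromo-4-(methoxymethyl)-3,5-bis(methoxymethoxy)phenoxy]triethylsilane | COCc1c(OCOC)cc(O[Si](CC)(CC)CC)c(Br)c1OCOC | intermediate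
7 | [3-(methoxymethyl)-2,4-bis(methoxymethoxy)-6-(triethylsilyloxy)phenyl]lithium | [Li]c1c(O[Si](CC)(CC)CC)cc(OCOC)c(COC)c1OCOC | intermediate
8 | lithium 4-(methoxymethyl)-3,5-bis(methoxymethoxy)-2-(triethylsilyl)phenolate | [Li+].[O-]c1cc(OCOC)c(COC)c(OCOC)c1[Si](CC)(CC)CC | intermediate
9 | 4-(methoxymethyl)-3,5-bis(methoxymethoxy)-2-(triethylsilyl)phenyl trifluoromethanesulfonate | COCc1c(OCOC)cc(OS(=O)(=O)C(F)(F)F)c([Si](CC)(CC)CC)c1OCOC | intermediate
10 | 3-methylbut-2-enal | CC(C)=CC=O | starting material
11 | 4-(methoxymethyl)-3,5-bis(methoxymethoxy)benzyne (aryne between the former C1 and C2) | COCC1=C(OCOC)C#CC=C1OCOC | intermediate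
12 | 4-(methoxymethyl)-3,5-bis(methoxymethoxy)-2-(2-methylprop-1-en-1-yl)-2H-benzo[b]oxete (racemic) | COCc1c(OCOC)cc2OC(C=C(C)C)c2c1OCOC | intermediate
13 | (6Z)-4-(methoxymethyl)-3,5-bis(methoxymethoxy)-6-(3-methylbut-2-en-1-ylidene)cyclohexa-2,4-dien-1-one | CC(C)=C/C=C1\C(=O)C=C(OCOC)C(COC)=C1OCOC | intermediate
14 | 6-(methoxymethyl)-5,7-bis(methoxymethoxy)-2,2-dimethyl-2H-chromene | COCc1c(OCOC)cc2OC(C)(C)C=Cc2c1OCOC | intermediate
15 | (S)-2-methylbutanoic acid | CC[C@H](C)C(=O)O | starting material
16 | (2S)-1-(1H-imidazol-1-yl)-2-methylbutan-1-one | CC[C@H](C)C(=O)n1ccnc1 | intermediate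
17 | (S)-N-methoxy-N,2-dimethylbutanamide | CC[C@H](C)C(=O)N(C)OC | intermediate
18 | [6-(methoxymethyl)-5,7-bis(methoxymethoxy)-2,2-dimethyl-2H-chromen-8-yl]lithium | [Li]c1c(OCOC)c(COC)c(OCOC)c2C=CC(C)(C)Oc12 | intermediate
19 | (2S)-1-[6-(methoxymethyl)-5,7-bis(methoxymethoxy)-2,2-dimethyl-2H-chromen-8-yl]-2-methylbutan-1-one | CC[C@H](C)C(=O)c1c(OCOC)c(COC)c(OCOC)c2C=CC(C)(C)Oc12 | intermediate
20 | (2S)-1-[5,7-dihydroxy-6-(methoxymethyl)-2,2-dimethyl-2H-chromen-8-yl]-2-methylbutan-1-one | CC[C@H](C)C(=O)c1c(O)c(COC)c(O)c2C=CC(C)(C)Oc12 | intermediate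
21 | pentan-3-one | CCC(=O)CC | starting material
22 | (pent-2-en-3-yloxy)trimethylsilane (E/Z mixture) | CC=C(CC)O[Si](C)(C)C | intermediate
23 | malonyl dichloride | O=C(Cl)CC(=O)Cl | starting material
24 | 6-ethyl-4-hydroxy-5-methyl-2H-pyran-2-one | CCc1oc(=O)cc(O)c1C | intermediate
25 | 7-hydroxy-2,2-dimethyl-8-[(2S)-2-methylbutanoyl]-6-methylidene-2H-chromen-5(6H)-one | C=C1C(=O)C2=C(OC(C)(C)C=C2)C(C(=O)[C@@H](C)CC)=C1O | intermediate
26 | 3-({5,7-dihydroxy-2,2-dimethyl-8-[(2S)-2-methylbutanoyl]-2H-chromen-6-yl}methyl)-6-ethyl-4-hydroxy-5-methyl-2H-pyran-2-one | CCc1oc(=O)c(Cc2c(O)c3C=CC(C)(C)Oc3c(C(=O)[C@@H](C)CC)c2O)c(O)c1C | target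

**Totals and risks**

Total step count: 12. Longest linear sequence: 9 steps (steps 1, 2, 3, 4, 5, 6, 8, 9, 12).

Steps most likely to fail:

1. Step 6. Fluoride attack on the hindered triethylsilyl group may be slow. The aryne may also be diverted into an ene reaction with the allylic methyl groups of the enal, or the o-quinone methide may be intercepted by a second aryne before it closes. The fallback leaves the route at compound 5 and returns at compound 14 without an aryne. TBAF in THF should cleave the silyl ether to 4-(methoxymethyl)-3,5-bis(methoxymethoxy)phenol F1. O-alkylation with 3-chloro-3-methylbut-1-yne (K2CO3, KI, acetone, or DBU with catalytic CuCl2) should give 2-(methoxymethyl)-1,3-bis(methoxymethoxy)-5-[(2-methylbut-3-yn-2-yl)oxy]benzene F2. Heating F2 in N,N-diethylaniline should trigger the propargyl Claisen rearrangement, 1,5-hydrogen shift and oxa-6π closure to 14; the two ortho positions of F2 are equivalent, so one chromene is expected.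

2. Step 8. Deprotonation may take place at the benzylic CH2OMe group (lateral lithiation followed by Wittig rearrangement) in competition with the ring position. Addition of the hindered aryllithium to the α-branched Weinreb amide may also be slower than its enolisation. The fallback leaves at compound 14 and returns at compound 19. NBS at low temperature should brominate the only free ring position to give 8-bromo-6-(methoxymethyl)-5,7-bis(methoxymethoxy)-2,2-dimethyl-2H-chromene F3. Fast bromine–lithium exchange (n-BuLi, THF, −78 °C) and addition to freshly distilled (S)-2-methylbutanal should give (2S)-1-[6-(methoxymethyl)-5,7-bis(methoxymethoxy)-2,2-dimethyl-2H-chromen-8-yl]-2-methylbutan-1-ol F4 as a mixture of carbinol epimers. Dess–Martin oxidation under buffered, non-basic conditions should then give 19.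

3. Step 12. The o-quinone methide may be recaptured by the released methanol or oligomerise faster than it is trapped at carbon, and the adduct may cyclodehydrate between the phenol and the pyrone hydroxyl. The fallback leaves at compound 19 and returns at compound 26 by a reductive coupling in place of the quinone methide route. DDQ in wet CH2Cl2 should oxidise the electron-rich benzylic methyl ether to 5,7-bis(methoxymethoxy)-2,2-dimethyl-8-[(2S)-2-methylbutanoyl]-2H-chromene-6-carbaldehyde F5. HCl in methanol should remove the MOM groups to give 5,7-dihydroxy-2,2-dimethyl-8-[(2S)-2-methylbutanoyl]-2H-chromene-6-carbaldehyde F6. A three-component reductive Knoevenagel reaction of F6 with pyrone 24 and Hantzsch ester (catalytic L-proline, CH2Cl2, rt) should then give 26.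

**Further compounds**

F1 | step 6 | 4-(methoxymethyl)-3,5-bis(methoxymethoxy)phenol | COCc1c(OCOC)cc(O)cc1OCOC
F2 | step 6 | 2-(methoxymethyl)-1,3-bis(methoxymethoxy)-5-[(2-methylbut-3-yn-2-yl)oxy]benzene | COCc1c(OCOC)cc(OC(C)(C)C#C)cc1OCOC
F3 | step 8 | 8-bromo-6-(methoxymethyl)-5,7-bis(methoxymethoxy)-2,2-dimethyl-2H-chromene | COCc1c(OCOC)c(Br)c2OC(C)(C)C=Cc2c1OCOC
F4 | step 8 | (2S)-1-[6-(methoxymethyl)-5,7-bis(methoxymethoxy)-2,2-dimethyl-2H-chromen-8-yl]-2-methylbutan-1-ol (both carbinol epimers) | CC[C@H](C)C(O)c1c(OCOC)c(COC)c(OCOC)c2C=CC(C)(C)Oc12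
F5 | step 12 | 5,7-bis(methoxymethoxy)-2,2-dimethyl-8-[(2S)-2-methylbutanoyl]-2H-chromene-6-carbaldehyde | CC[C@H](C)C(=O)c1c(OCOC)c(C=O)c(OCOC)c2C=CC(C)(C)Oc12
F6 | step 12 | 5,7-dihydroxy-2,2-dimethyl-8-[(2S)-2-methylbutanoyl]-2H-chromene-6-carbaldehyde | CC[C@H](C)C(=O)c1c(O)c(C=O)c(O)c2C=CC(C)(C)Oc12
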